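The target is a 19-membered ring of four arenes: ring A (methoxy-bearing), ring B (para-phenylene), ring C (phenol) and ring D (meta-phenylene), joined by two ether oxygens and two CH2–CH2 bridges. The route rests on cutting the CH2–CH2 bond between ring D and ring A. Both carbons are benzylic, so this bond can arise when SO2 is expelled photochemically from a CH2–SO2–CH2 unit. The precursor is therefore a 20-membered bis-benzylic sulfone, closed beforehand by double S-alkylation of sulfide and carrying the ring C phenol as a methoxymethyl (MOM) ether. One irradiation forms the last C–C bond and contracts the ring to its final size.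

Key step: step 12

Remark: the target has no stereocentre. The Wittig olefin is carried as an E/Z mixture because hydrogenation removes the geometry, and the transient sulfoxide is racemic at sulfur.

Step 1
Reactants: 1 methyl 3-hydroxy-4-methoxybenzoate; 2 4-fluorobenzaldehyde
Product: 3 methyl 3-(4-formylphenoxy)-4-methoxybenzoate
Conditions: K2CO3, dry DMF, 120 °C
Reagents that add atoms: none
Why: Nucleophilic aromatic substitution (SNAr), in which the para-formyl group activates the C–F bond toward the phenoxide of 1 while the non-enolisable aldehyde and the methyl ester tolerate anhydrous carbonate.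

Step 2
Reactants: 3 methyl 3-(4-formylphenoxy)-4-methoxybenzoate
Product: 4 methyl 3-[4-(hydroxymethyl)phenoxy]-4-methoxybenzoate
Conditions: NaBH4, MeOH/THF, 0 °C
Reagents that add atoms: none
Why: Chemoselective borohydride reduction, since NaBH4 reduces the aryl aldehyde quickly at 0 °C and leaves the aryl methyl ester untouched.

Step 3
Reactants: 4 methyl 3-[4-(hydroxymethyl)phenoxy]-4-methoxybenzoate
Product: 5 {4-[2-methoxy-5-(methoxycarbonyl)phenoxy]benzyl}triphenylphosphonium bromide
Conditions: PPh3·HBr, MeCN, reflux
Reagents that add atoms: triphenylphosphine hydrobromide, [Br-].c1ccc(cc1)[PH+](c1ccccc1)c1ccccc1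
Why: Acid-promoted phosphonium salt formation from a benzylic alcohol, in which the para-aryloxy group eases departure of the protonated hydroxyl so that PPh3 captures the benzylic carbon directly and a separate halogenation is avoided.

Step 4
Reactants: 6 3,4-dihydroxybenzaldehyde
Product: 7 3-hydroxy-4-(methoxymethoxy)benzaldehyde
Conditions: MOMCl (1.05 equiv), K2CO3, acetone, 0 °C → rt
Reagents that add atoms: chloromethyl methyl ether (MOMCl), COCCl
Why: Regioselective Williamson-type O-alkylation, because the 4-OH conjugated to the para-formyl group is the more acidic phenol, so its phenoxide forms first and is alkylated while the 3-OH stays free.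

Step 5
Reactants: 7 3-hydroxy-4-(methoxymethoxy)benzaldehyde; 8 methyl 3-iodobenzoate
Product: 9 methyl 3-[5-formyl-2-(methoxymethoxy)phenoxy]benzoate
Conditions: CuI (10 mol%), N,N-dimethylglycine·HCl (30 mol%), Cs2CO3, dry dioxane, 90 °C
Reagents that add atoms: none
Why: Ligand-accelerated Ullmann diaryl ether coupling, in which the ester-activated aryl iodide reacts readily with the copper phenoxide of 7 and the MOM acetal, the aldehyde and the ester are stable to Cs2CO3 in dry dioxane.

Step 6
Reactants: 5 {4-[2-methoxy-5-(methoxycarbonyl)phenoxy]benzyl}triphenylphosphonium bromide; 9 methyl 3-[5-formyl-2-(methoxymethoxy)phenoxy]benzoate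
Product: 11 methyl 4-methoxy-3-[4-(2-{3-[3-(methoxycarbonyl)phenoxy]-4-(methoxymethoxy)phenyl}ethenyl)phenoxy]benzoate (E/Z mixture), via phosphonium ylide 10 (not isolated)
Conditions: K2CO3, 18-crown-6 (cat.), CH2Cl2, reflux
Reagents that add atoms: none
Why: Wittig olefination with a semi-stabilised benzylic ylide generated under solid–liquid phase-transfer conditions, which are mild enough for both methyl esters and the MOM acetal; the alkene geometry is of no consequence.

Step 7
Reactants: 11 methyl 4-methoxy-3-[4-(2-{3-[3-(methoxycarbonyl)phenoxy]-4-(methoxymethoxy)phenyl}ethenyl)phenoxy]benzoate (E/Z mixture)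
Product: 12 methyl 4-methoxy-3-[4-(2-{3-[3-(methoxycarbonyl)phenoxy]-4-(methoxymethoxy)phenyl}ethyl)phenoxy]benzoate
Conditions: H2 (1 atm), 10% Pd/C, EtOAc, Et3N (trace), rt
Reagents that add atoms: none
Why: Heterogeneous catalytic hydrogenation of the stilbene double bond; the molecule has no benzylic C–O bond, so the aryl ethers, the esters and the MOM acetal should be inert.

Step 8
Reactants: 12 methyl 4-methoxy-3-[4-(2-{3-[3-(methoxycarbonyl)phenoxy]-4-(methoxymethoxy)phenyl}ethyl)phenoxy]benzoate
Product: 13 [3-(4-{2-[3-(3-(hydroxymethyl)phenoxy)-4-(methoxymethoxy)phenyl]ethyl}phenoxy)-4-methoxyphenyl]methanol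
Conditions: LiAlH4, THF, 0 °C; Fieser work-up
Reagents that add atoms: none
Why: Hydride reduction of both aryl methyl esters to benzylic alcohols with LiAlH4, with ethers and acetal inert and a basic work-up that keeps the MOM group.

Step 9
Reactants: 13 [3-(4-{2-[3-(3-(hydroxymethyl)phenoxy)-4-(methoxymethoxy)phenyl]ethyl}phenoxy)-4-methoxyphenyl]methanol
Product: 14 4-(bromomethyl)-2-(4-{2-[3-(3-(bromomethyl)phenoxy)-4-(methoxymethoxy)phenyl]ethyl}phenoxy)-1-methoxybenzene
Conditions: CBr4, PPh3, CH2Cl2, 0 °C
Reagents that add atoms: carbon tetrabromide, BrC(Br)(Br)Br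
Why: Appel bromination, in which bromide displaces the alkoxyphosphonium groups under essentially neutral conditions that spare the acid-labile MOM acetal; the electron-rich ring A bromide is carried forward without storage.

Step 10
Reactants: 14 4-(bromomethyl)-2-(4-{2-[3-(3-(bromomethyl)phenoxy)-4-(methoxymethoxy)phenyl]ethyl}phenoxy)-1-methoxybenzene
Product: 15 macrocyclic sulfide (20-membered thiacyclophane; ring A CH2–S–CH2 ring D; MOM ether on ring C)
Conditions: Na2S/Al2O3, CH2Cl2/EtOH (10:1 v/v), slow addition of 14, ca. 2 mM, rt
Reagents that add atoms: sodium sulfide, [Na+].[Na+].[S-2]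
Why: Double SN2 S-alkylation (thiacyclophane synthesis), in which the first displacement gives a benzylic thiolate that closes the 20-membered ring on the second benzylic bromide, while the supported sulfide, the dilution and the weakly protic medium hold back oligomerisation and solvolysis of the ring A bromide.

Step 11
Reactants: 15 macrocyclic sulfide (20-membered thiacyclophane; ring A CH2–S–CH2 ring D; MOM ether on ring C)
Product: 17 macrocyclic bis-benzylic sulfone (20-membered ring; ring A CH2–SO2–CH2 ring D; MOM ether on ring C), via macrocyclic sulfoxide 16 (not isolated)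
Conditions: mCPBA (2.2 equiv), CH2Cl2, 0 °C → rt
Reagents that add atoms: mCPBA (3-chloroperoxybenzoic acid), OOC(=O)c1cccc(Cl)c1
Why: Peracid oxidation of sulfide to sulfone through the sulfoxide; sulfur is far more nucleophilic than the alkoxyarenes, so two equivalents at low temperature should stop at the sulfone.

Step 12
Reactants: 17 macrocyclic bis-benzylic sulfone (20-membered ring; ring A CH2–SO2–CH2 ring D; MOM ether on ring C)
Product: 18 MOM-protected macrocycle (19-membered ring; ring A CH2–CH2 ring D; MOM ether on ring C)
Conditions: hν (254 nm, low-pressure Hg lamp, quartz), degassed benzene, ca. 1 mM, Ar, rt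
Reagents that add atoms: none
Why: Excitation at 254 nm, directly or by energy transfer from benzene, homolyses a benzylic C–S bond, most readily the one at the ring A carbon whose radical is stabilised by the para-methoxy group, and the arylmethanesulfonyl radical then loses SO2 rapidly to give the second benzylic radical. The two radical centres stay tied together by the chain ring D–O–ring C–CH2CH2–ring B–O–ring A and combine to the CH2–CH2 bond. The closest known reaction type is photochemical or pyrolytic SO2 extrusion from dibenzyl sulfones, used to contract thiacyclophane dioxides to cyclophanes. The 19-membered ring is not closed from an open chain but arises by contraction of the existing 20-membered ring through intramolecular radical–radical combination. No stereocentre is formed. The step needs recombination to outrun radical escape (hydrogen abstraction, intermolecular coupling) and photoreactions of the diaryl ethers, which the tether, high dilution, exclusion of oxygen and stopping the irradiation once 17 is consumed should secure; no regiochemical question arises because only the two benzylic carbons are joined.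

Step 13
Reactants: 18 MOM-protected macrocycle (19-membered ring; ring A CH2–CH2 ring D; MOM ether on ring C)
Product: 19 target macrocycle CNP0132125.0 (free phenol on ring C)
Conditions: conc. HCl (cat.), MeOH/THF, 50 °C
Reagents that add atoms: none
Why: Acid-catalysed acetal cleavage by transacetalisation to methanol, to which the aryl methyl ether and the diaryl ethers are inert.

Compound list

1 | methyl 3-hydroxy-4-methoxybenzoate | COC(=O)c1ccc(OC)c(O)c1 | starting material
2 | 4-fluorobenzaldehyde | O=Cc1ccc(F)cc1 | starting material
3 | methyl 3-(4-formylphenoxy)-4-methoxybenzoate | COC(=O)c1ccc(OC)c(Oc2ccc(C=O)cc2)c1 | intermediate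
4 | methyl 3-[4-(hydroxymethyl)phenoxy]-4-methoxybenzoate | COC(=O)c1ccc(OC)c(Oc2ccc(CO)cc2)c1 | intermediate
5 | {4-[2-methoxy-5-(methoxycarbonyl)phenoxy]benzyl}triphenylphosphonium bromide | COC(=O)c1ccc(OC)c(Oc2ccc(C[P+](c3ccccc3)(c3ccccc3)c3ccccc3)cc2)c1.[Br-] | intermediate
6 | 3,4-dihydroxybenzaldehyde | O=Cc1ccc(O)c(O)c1 | starting material
7 | 3-hydroxy-4-(methoxymethoxy)benzaldehyde | COCOc1ccc(C=O)cc1O | intermediate
8 | methyl 3-iodobenzoate | COC(=O)c1cccc(I)c1 | starting material
9 | methyl 3-[5-formyl-2-(methoxymethoxy)phenoxy]benzoate | COCOc1ccc(C=O)cc1Oc1cccc(c1)C(=O)OC | intermediate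
10 | phosphonium ylide: methyl 4-methoxy-3-{4-[(triphenylphosphoranylidene)methyl]phenoxy}benzoate | COC(=O)c1ccc(OC)c(Oc2ccc(C=P(c3ccccc3)(c3ccccc3)c3ccccc3)cc2)c1 | intermediate (not isolated)
11 | methyl 4-methoxy-3-[4-(2-{3-[3-(methoxycarbonyl)phenoxy]-4-(methoxymethoxy)phenyl}ethenyl)phenoxy]benzoate (E/Z mixture; geometry not defined) | COC(=O)c1ccc(OC)c(Oc2ccc(C=Cc3ccc(OCOC)c(Oc4cccc(c4)C(=O)OC)c3)cc2)c1 | intermediate
12 | methyl 4-methoxy-3-[4-(2-{3-[3-(methoxycarbonyl)phenoxy]-4-(methoxymethoxy)phenyl}ethyl)phenoxy]benzoate | COC(=O)c1ccc(OC)c(Oc2ccc(CCc3ccc(OCOC)c(Oc4cccc(c4)C(=O)OC)c3)cc2)c1 | intermediate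
13 | [3-(4-{2-[3-(3-(hydroxymethyl)phenoxy)-4-(methoxymethoxy)phenyl]ethyl}phenoxy)-4-methoxyphenyl]methanol (open-chain diol) | COc1ccc(CO)cc1Oc1ccc(CCc2ccc(OCOC)c(Oc3cccc(CO)c3)c2)cc1 | intermediate
14 | 4-(bromomethyl)-2-(4-{2-[3-(3-(bromomethyl)phenoxy)-4-(methoxymethoxy)phenyl]ethyl}phenoxy)-1-methoxybenzene (open-chain dibromide) | COc1ccc(CBr)cc1Oc1ccc(CCc2ccc(OCOC)c(Oc3cccc(CBr)c3)c2)cc1 | intermediate
15 | macrocyclic sulfide, 20-membered: ring A (CH2 at C-1; O–ring B at C-3; OMe at C-4) – O – ring B (1,4) – CH2CH2 – ring C (chain at C-1; O–ring D at C-3; OMOM at C-4) – O – ring D (1,3) – CH2–S–CH2 – ring A | COc1ccc2cc1Oc1ccc(cc1)CCc1ccc(OCOC)c(c1)Oc1cccc(c1)CSC2 | intermediate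
16 | macrocyclic sulfoxide: as 15 with CH2–S(=O)–CH2 (racemic at sulfur) | COc1ccc2cc1Oc1ccc(cc1)CCc1ccc(OCOC)c(c1)Oc1cccc(c1)CS(=O)C2 | intermediate (not isolated)
17 | macrocyclic bis-benzylic sulfone, 20-membered: as 15 with CH2–SO2–CH2 between ring D and ring A | COc1ccc2cc1Oc1ccc(cc1)CCc1ccc(OCOC)c(c1)Oc1cccc(c1)CS(=O)(=O)C2 | intermediate
18 | MOM-protected macrocycle, 19-membered: as 15 with CH2–CH2 between ring D and ring A | COc1ccc2cc1Oc1ccc(cc1)CCc1ccc(OCOC)c(c1)Oc1cccc(c1)CC2 | intermediate
19 | target CNP0132125.0: 19-membered macrocycle with OMe on ring A and free OH on ring C | COc1ccc2cc1Oc1ccc(cc1)CCc1ccc(O)c(c1)Oc1cccc(c1)CC2 | target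

Total step count: 13.
Longest linear sequence: 11 steps (steps 1, 2, 3 and 6 to 13, from compound 1); the ring C–ring D fragment is made in a two-step side branch (steps 4 and 5).

Steps most likely to fail

Step 12. The benzylic radicals may escape recombination by abstracting hydrogen or coupling between molecules, and the diaryl ethers may undergo their own photoreactions under 254 nm light. The fallback sets out from sulfone 17 and replaces radical extrusion by an ionic contraction, the Ramberg–Bäcklund reaction in its Chan variant (KOH/Al2O3, CBr2F2, t-BuOH/CH2Cl2, 0 °C → rt). α-Bromination of a benzylic sulfone carbanion, 1,3-elimination to the episulfone and loss of SO2 should give the 19-membered macrocyclic stilbene F1 as an E/Z mixture. Hydrogenation (H2, 10% Pd/C, EtOAc, rt) then saturates the new double bond and rejoins the route at 18.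

Step 10. Intermolecular S-alkylation may outrun ring closure and give oligomers, or the ring A benzylic bromide may ionise and be lost to solvolysis before sulfur arrives. The fallback sets out from dibromide 14 and gives up the sulfur detour for a direct reductive C–C macrocyclisation. Intramolecular Wurtz-type coupling with the sodium tetraphenylethylene reagent (Na, tetraphenylethylene, THF, −78 °C, slow addition of 14 under high dilution) should join the two benzylic carbons in an aprotic medium at low temperature. It comes back to the route at 18 and makes no new isolated compound.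

Step 9. Ionisation of the electron-rich ring A benzylic bromide during formation or chromatography may cause decomposition, and traces of HBr may cost the MOM acetal. The fallback sets out from diol 13 and uses a sturdier latent electrophile. Corey–Kim chlorination (NCS, Me2S, CH2Cl2, −20 → 0 °C) should give the bis(benzylic chloride) F2, which can be purified and stored. F2 is then cyclised with Na2S·9H2O and catalytic NaI in DMF under slow addition at rt, the iodide activating each chloride only in the flask, and the route is rejoined at sulfide 15.

Further compounds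

F1 | step 12 | macrocyclic stilbene, 19-membered: as 18 with CH=CH between ring D and ring A (E/Z mixture; geometry not defined) | COc1ccc2cc1Oc1ccc(cc1)CCc1ccc(OCOC)c(c1)Oc1cccc(c1)C=C2
F0 | step 10 | none | none
F2 | step 9 | 4-(chloromethyl)-2-(4-{2-[3-(3-(chloromethyl)phenoxy)-4-(methoxymethoxy)phenyl]ethyl}phenoxy)-1-methoxybenzene | COc1ccc(CCl)cc1Oc1ccc(CCc2ccc(OCOC)c(Oc3cccc(CCl)c3)c2)cc1
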